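**Plan**

Pyran numbering: O1, C2 (methyl), C3 (formyl), C4 (CH2CO2R side chain), C5 (CO2Me), C6. Abbreviations: PMB = 4-methoxybenzyl, TES = triethylsilyl, TBS = tert-butyldimethylsilyl.

- Cuts, in retrosynthetic order: the O1–C6 enol-ether bond; the side-chain ester C–O bond to hydroxytyrosol; the C4–C5 bond together with a temporary enol-lactone C–O bond; the side-chain C=C (olefination at C4); the C3–CH2O bond.
- Enabling feature: C6, C5 (with its ester), C4, the side-chain CH2 and the side-chain carboxyl carbon make up, with one oxygen, a 5-methoxycarbonyl-3,4-dihydropyran-2-one (ring A). This enol lactone is the closed form of the C6 formyl enol and the side-chain acyl group.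
- Forward order: the C2–C3 unit is extended to an E-enal; carbene-catalysed oxidative annulation with methyl 3-oxopropanoate closes ring A; alcoholysis by silylated hydroxytyrosol opens ring A; the C2 hydroxyl then closes the dihydropyran (ring B) on C6; the C3 formyl group is unmasked last.
- Stereochemistry: C2 comes from methyl (S)-3-hydroxybutanoate, C3 from the anti-selective dianion alkylation, C4 from the chiral triazolium catalyst.

Key step: step 7

Assumption (catalyst sense): the (5aR,10bS) aminoindanol triazolium is taken to shield the Re face of the β-carbon of the derived acyl azolium; if a trial shows the opposite sense, the mirror-image (5aS,10bR) salt, equally available, is substituted with no other change.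

Assumption (reagent): 4-methoxybenzyl chloromethyl ether is treated as a purchasable, cold-stored reagent.

**Route**

Step 1
Reactants: 1 methyl (S)-3-hydroxybutanoate; 2 4-methoxybenzyl chloromethyl ether
Product: 3 methyl (2S,3S)-3-hydroxy-2-[(PMB-oxy)methyl]butanoate
Conditions: LiN(i-Pr)2 (2.2 equiv), THF, −78 → −20 °C; then 2, DMPU, −78 → −20 °C; aq. NH4Cl
Reagents that add atoms: none
Why: Fráter–Seebach alkylation: the six-membered lithium chelate of the β-hydroxy ester dianion is alkylated by the reactive chloromethyl ether on the enolate face away from the C3 methyl group, which sets the new centre anti to the hydroxyl (2S,3S).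

Step 2
Reactants: 3 methyl (2S,3S)-3-hydroxy-2-[(PMB-oxy)methyl]butanoate
Product: 4 methyl (2S,3S)-2-[(PMB-oxy)methyl]-3-(TES-oxy)butanoate
Conditions: Et3SiCl, imidazole, DMF, 0 °C → rt
Reagents that add atoms: chlorotriethylsilane, CC[Si](Cl)(CC)CC
Why: Standard silylation of a secondary alcohol with a silyl chloride and imidazole; the triethylsilyl ether tolerates hydride, ylide, carbene and acyl-transfer conditions yet is later cleaved by mild acid under which aryl tert-butyldimethylsilyl ethers survive.

Step 3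
Reactants: 4 methyl (2S,3S)-2-[(PMB-oxy)methyl]-3-(TES-oxy)butanoate
Product: 5 (2S,3S)-2-[(PMB-oxy)methyl]-3-(TES-oxy)butan-1-ol
Conditions: (i-Bu)2AlH (2.5 equiv), CH2Cl2, −78 → 0 °C; aq. potassium sodium tartrate
Reagents that add atoms: none
Why: Full ester-to-alcohol reduction with (i-Bu)2AlH is more dependable than a partial reduction at this branched centre, and the silyl and PMB ethers are inert to the hydride.

Step 4
Reactants: 5 (2S,3S)-2-[(PMB-oxy)methyl]-3-(TES-oxy)butan-1-ol
Product: 6 (2S,3S)-2-[(PMB-oxy)methyl]-3-(TES-oxy)butanal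
Conditions: Dess–Martin periodinane, pyridine, CH2Cl2, 0 °C → rt
Reagents that add atoms: none
Why: Dess–Martin oxidation with pyridine buffer gives the α-branched aldehyde under near-neutral conditions that avoid epimerisation and β-elimination of the silyloxy group; the aldehyde is used crude at once.

Step 5
Reactants: 6 (2S,3S)-2-[(PMB-oxy)methyl]-3-(TES-oxy)butanal
Product: 7 (2E,4S,5S)-4-[(PMB-oxy)methyl]-5-(TES-oxy)hex-2-enal
Conditions: Ph3P=CHCHO (1.5 equiv), toluene, 80 °C
Reagents that add atoms: (triphenylphosphoranylidene)acetaldehyde, O=CC=P(c1ccccc1)(c1ccccc1)c1ccccc1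
Why: Wittig olefination with the formyl-stabilised ylide gives the E-enal under thermodynamic control in a neutral medium that leaves the α-centre and both ethers untouched.

Step 6
Reactants: 8 methyl 3,3-dimethoxypropanoate
Product: 9 methyl 3-oxopropanoate (methyl formylacetate, largely as its enol)
Conditions: 2 M aq. HCl, THF, 0 °C → rt; saturate with NaCl, extract (CH2Cl2), dry, use at once
Reagents that add atoms: water, O
Why: Acid-catalysed acetal hydrolysis frees the formyl ester, which exists largely as its hydrogen-bonded enol and is used at once because it trimerises on standing.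

Step 7
Reactants: 7 (2E,4S,5S)-4-[(PMB-oxy)methyl]-5-(TES-oxy)hex-2-enal; 9 methyl 3-oxopropanoate
Product: 10 methyl (4R)-4-[(2S,3S)-1-(PMB-oxy)-3-(TES-oxy)butan-2-yl]-2-oxo-3,4-dihydro-2H-pyran-5-carboxylate
Conditions: (5aR,10bS)-2-mesityl-5a,10b-dihydro-4H,6H-indeno[2,1-b][1,2,4]triazolo[4,3-d][1,4]oxazin-2-ium chloride (10 mol%), i-Pr2NEt (20 mol%), LiCl (0.5 equiv), 3,3',5,5'-tetra-tert-butyldiphenoquinone (1.2 equiv), 9 (2 equiv, slow addition), 4 Å MS, toluene–THF, 0 °C → rt
Reagents that add atoms: none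
Why: The carbene adds to the formyl group of 7, the Breslow intermediate is oxidised by the diphenoquinone to the α,β-unsaturated acyl azolium, the enol of 9 adds through carbon to the β-carbon (future C4), and the formyl enol oxygen of the adduct is then acylated with release of the carbene. This is the carbene-catalysed oxidative annulation of enals with 1,3-dicarbonyl compounds (acyl azolium Michael addition/lactonisation), with a formyl ester as the dicarbonyl partner, whose aldehyde is masked as the enol and so should not engage the carbene. Ring A closes by 6-exo-trig attack of the enol oxygen on the acyl azolium carbonyl. The new C4 centre is set by the catalyst: the indane wall is expected to cover the Re face of the s-cis acyl azolium, so the enol adds to the Si face and gives 4R, while the γ-centre, which carries no polar group directly, should exert only a weak bias of its own. The step needs β- rather than γ-reactivity and C–C before C–O bond formation: the unhindered β-hydrogen-bearing carbon, the weak catalytic base and the LiCl-organised, stabilised enol favour conjugate addition, and a kinetic O-acyl adduct would still converge on 10 by a Claisen-type [3,3] shift.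

Step 8
Reactants: 11 hydroxytyrosol
Product: 12 2-[3,4-bis(TBS-oxy)phenyl]ethyl TBS ether
Conditions: t-BuMe2SiCl (3.6 equiv), imidazole, DMF, rt
Reagents that add atoms: tert-butyldimethylsilyl chloride, CC(C)(C)[Si](C)(C)Cl
Why: Exhaustive silylation of the two phenols and the primary alcohol with a silyl chloride and imidazole.

Step 9
Reactants: 12 2-[3,4-bis(TBS-oxy)phenyl]ethyl TBS ether
Product: 13 2-[3,4-bis(TBS-oxy)phenyl]ethanol
Conditions: (+)-camphor-10-sulfonic acid (0.1 equiv), MeOH–CH2Cl2 (1:1), 0 °C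
Reagents that add atoms: none
Why: Acid-catalysed methanolysis removes the primary alkyl silyl ether far faster than the aryl silyl ethers, which are the acid-stable class, so only the alcohol needed for the ester is freed.

Step 10
Reactants: 10 methyl (4R)-4-[(2S,3S)-1-(PMB-oxy)-3-(TES-oxy)butan-2-yl]-2-oxo-3,4-dihydro-2H-pyran-5-carboxylate; 13 2-[3,4-bis(TBS-oxy)phenyl]ethanol
Product: 14 5-{2-[3,4-bis(TBS-oxy)phenyl]ethyl} 1-methyl (3R)-2-formyl-3-[(2S,3S)-1-(PMB-oxy)-3-(TES-oxy)butan-2-yl]pentanedioate (C2 epimers in equilibrium with the enol)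
Conditions: 4-(dimethylamino)pyridine (1.0 equiv), 13 (1.2 equiv), CH2Cl2, 0 °C → rt; dilute citric acid wash
Reagents that add atoms: none
Why: Nucleophile-catalysed acyl transfer (alcoholysis of an enol lactone, a vinylogous mixed anhydride): the primary alcohol takes the acyl group and the formyl enol leaves, which installs the side-chain ester and frees C6 without touching a stereocentre.

Step 11
Reactants: 14 5-{2-[3,4-bis(TBS-oxy)phenyl]ethyl} 1-methyl (3R)-2-formyl-3-[(2S,3S)-1-(PMB-oxy)-3-(TES-oxy)butan-2-yl]pentanedioate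
Product: 17 methyl (2S,3S,4R)-4-(2-{2-[3,4-bis(TBS-oxy)phenyl]ethoxy}-2-oxoethyl)-2-methyl-3-[(PMB-oxy)methyl]-3,4-dihydro-2H-pyran-5-carboxylate, via hydroxy formyl ester 15 (not isolated), via lactol 16 (not isolated)
Conditions: (+)-camphor-10-sulfonic acid (0.2 equiv), THF–H2O (10:1), rt; then solvent switch to toluene, 4 Å MS, 40 °C
Reagents that add atoms: none
Why: Mild aqueous acid hydrolyses the TES ether while aryl TBS and PMB ethers stay, the freed C2 hydroxyl adds reversibly to the C6 formyl group (six-membered hemiacetal, faster than lactonisation on the side-chain ester), and acid-catalysed dehydration of the lactol gives the conjugated β-alkoxyacrylate as the thermodynamic sink, with C2 keeping its configuration because its C–O bond is never broken.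

Step 12
Reactants: 17 methyl (2S,3S,4R)-4-(2-{2-[3,4-bis(TBS-oxy)phenyl]ethoxy}-2-oxoethyl)-2-methyl-3-[(PMB-oxy)methyl]-3,4-dihydro-2H-pyran-5-carboxylate
Product: 18 methyl (2S,3S,4R)-4-(2-{2-[3,4-bis(TBS-oxy)phenyl]ethoxy}-2-oxoethyl)-3-(hydroxymethyl)-2-methyl-3,4-dihydro-2H-pyran-5-carboxylate
Conditions: DDQ (1.3 equiv), CH2Cl2–pH 7 phosphate buffer (10:1), 0 °C
Reagents that add atoms: none
Why: Oxidative PMB cleavage by DDQ (benzylic hydride abstraction and hydrolysis of the oxocarbenium ion) under buffered conditions at 0 °C, where the electron-poor alkoxyacrylate and the bulky, weakly donating aryl silyl ethers should not be oxidised.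

Step 13
Reactants: 18 methyl (2S,3S,4R)-4-(2-{2-[3,4-bis(TBS-oxy)phenyl]ethoxy}-2-oxoethyl)-3-(hydroxymethyl)-2-methyl-3,4-dihydro-2H-pyran-5-carboxylate
Product: 19 methyl (2S,3R,4R)-4-(2-{2-[3,4-bis(TBS-oxy)phenyl]ethoxy}-2-oxoethyl)-3-formyl-2-methyl-3,4-dihydro-2H-pyran-5-carboxylate
Conditions: Dess–Martin periodinane, pyridine, CH2Cl2, 0 °C → rt
Reagents that add atoms: none
Why: Dess–Martin oxidation of the primary alcohol under pyridine buffering gives the aldehyde without base, and the C3 centre, trans to both neighbours, is in its favoured arrangement so epimerisation is not expected.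

Step 14
Reactants: 19 methyl (2S,3R,4R)-4-(2-{2-[3,4-bis(TBS-oxy)phenyl]ethoxy}-2-oxoethyl)-3-formyl-2-methyl-3,4-dihydro-2H-pyran-5-carboxylate
Product: 20 methyl (2S,3R,4R)-4-{2-[2-(3,4-dihydroxyphenyl)ethoxy]-2-oxoethyl}-3-formyl-2-methyl-3,4-dihydro-2H-pyran-5-carboxylate
Conditions: Bu4NF (2.4 equiv), AcOH (2.4 equiv), THF, 0 °C
Reagents that add atoms: none
Why: Fluoride cleavage of aryl silyl ethers is fast, and buffering with acetic acid keeps the medium near neutral so that the formyl-bearing C3 centre, the alkoxyacrylate and the catechol are preserved.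

**Compound list**

1 | methyl (S)-3-hydroxybutanoate | C[C@H](O)CC(=O)OC | starting material
2 | 4-methoxybenzyl chloromethyl ether | COc1ccc(COCCl)cc1 | starting material
3 | methyl (2S,3S)-3-hydroxy-2-[(PMB-oxy)methyl]butanoate | C[C@H](O)[C@H](COCc1ccc(OC)cc1)C(=O)OC | intermediate
4 | methyl (2S,3S)-2-[(PMB-oxy)methyl]-3-(TES-oxy)butanoate | C[C@H](O[Si](CC)(CC)CC)[C@H](COCc1ccc(OC)cc1)C(=O)OC | intermediate
5 | (2S,3S)-2-[(PMB-oxy)methyl]-3-(TES-oxy)butan-1-ol | C[C@H](O[Si](CC)(CC)CC)[C@H](COCc1ccc(OC)cc1)CO | intermediate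
6 | (2S,3S)-2-[(PMB-oxy)methyl]-3-(TES-oxy)butanal | C[C@H](O[Si](CC)(CC)CC)[C@H](COCc1ccc(OC)cc1)C=O | intermediate
7 | (2E,4S,5S)-4-[(PMB-oxy)methyl]-5-(TES-oxy)hex-2-enal | O=C/C=C/[C@@H](COCc1ccc(OC)cc1)[C@H](C)O[Si](CC)(CC)CC | intermediate
8 | methyl 3,3-dimethoxypropanoate | COC(=O)CC(OC)OC | starting material
9 | methyl 3-oxopropanoate | COC(=O)CC=O | intermediate
10 | methyl (4R)-4-[(2S,3S)-1-(PMB-oxy)-3-(TES-oxy)butan-2-yl]-2-oxo-3,4-dihydro-2H-pyran-5-carboxylate | O=C1C[C@H]([C@@H](COCc2ccc(OC)cc2)[C@H](C)O[Si](CC)(CC)CC)C(C(=O)OC)=CO1 | intermediate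
11 | hydroxytyrosol, 2-(3,4-dihydroxyphenyl)ethanol | OCCc1ccc(O)c(O)c1 | starting material
12 | 2-[3,4-bis(TBS-oxy)phenyl]ethyl TBS ether | CC(C)(C)[Si](C)(C)OCCc1ccc(O[Si](C)(C)C(C)(C)C)c(O[Si](C)(C)C(C)(C)C)c1 | intermediate
13 | 2-[3,4-bis(TBS-oxy)phenyl]ethanol | OCCc1ccc(O[Si](C)(C)C(C)(C)C)c(O[Si](C)(C)C(C)(C)C)c1 | intermediate
14 | 5-{2-[3,4-bis(TBS-oxy)phenyl]ethyl} 1-methyl (3R)-2-formyl-3-[(2S,3S)-1-(PMB-oxy)-3-(TES-oxy)butan-2-yl]pentanedioate (C2 epimers, enol tautomer in equilibrium) | COC(=O)C(C=O)[C@H](CC(=O)OCCc1ccc(O[Si](C)(C)C(C)(C)C)c(O[Si](C)(C)C(C)(C)C)c1)[C@@H](COCc1ccc(OC)cc1)[C@H](C)O[Si](CC)(CC)CC | intermediate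
15 | 5-{2-[3,4-bis(TBS-oxy)phenyl]ethyl} 1-methyl (3R)-2-formyl-3-[(2S,3S)-3-hydroxy-1-(PMB-oxy)butan-2-yl]pentanedioate (C2 epimers) | COC(=O)C(C=O)[C@H](CC(=O)OCCc1ccc(O[Si](C)(C)C(C)(C)C)c(O[Si](C)(C)C(C)(C)C)c1)[C@@H](COCc1ccc(OC)cc1)[C@H](C)O | intermediate
16 | methyl (2S,3S,4R)-4-(2-{2-[3,4-bis(TBS-oxy)phenyl]ethoxy}-2-oxoethyl)-6-hydroxy-2-methyl-3-[(PMB-oxy)methyl]tetrahydro-2H-pyran-5-carboxylate (target numbering; C5 and C6 as mixtures) | COC(=O)C1C(O)O[C@@H](C)[C@H](COCc2ccc(OC)cc2)[C@H]1CC(=O)OCCc1ccc(O[Si](C)(C)C(C)(C)C)c(O[Si](C)(C)C(C)(C)C)c1 | intermediate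
17 | methyl (2S,3S,4R)-4-(2-{2-[3,4-bis(TBS-oxy)phenyl]ethoxy}-2-oxoethyl)-2-methyl-3-[(PMB-oxy)methyl]-3,4-dihydro-2H-pyran-5-carboxylate | COC(=O)C1=CO[C@@H](C)[C@H](COCc2ccc(OC)cc2)[C@H]1CC(=O)OCCc1ccc(O[Si](C)(C)C(C)(C)C)c(O[Si](C)(C)C(C)(C)C)c1 | intermediate
18 | methyl (2S,3S,4R)-4-(2-{2-[3,4-bis(TBS-oxy)phenyl]ethoxy}-2-oxoethyl)-3-(hydroxymethyl)-2-methyl-3,4-dihydro-2H-pyran-5-carboxylate | COC(=O)C1=CO[C@@H](C)[C@H](CO)[C@H]1CC(=O)OCCc1ccc(O[Si](C)(C)C(C)(C)C)c(O[Si](C)(C)C(C)(C)C)c1 | intermediate
19 | methyl (2S,3R,4R)-4-(2-{2-[3,4-bis(TBS-oxy)phenyl]ethoxy}-2-oxoethyl)-3-formyl-2-methyl-3,4-dihydro-2H-pyran-5-carboxylate | COC(=O)C1=CO[C@@H](C)[C@H](C=O)[C@H]1CC(=O)OCCc1ccc(O[Si](C)(C)C(C)(C)C)c(O[Si](C)(C)C(C)(C)C)c1 | intermediate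
20 | methyl (2S,3R,4R)-4-{2-[2-(3,4-dihydroxyphenyl)ethoxy]-2-oxoethyl}-3-formyl-2-methyl-3,4-dihydro-2H-pyran-5-carboxylate | COC(=O)C1=CO[C@@H](C)[C@H](C=O)[C@H]1CC(=O)OCCc1ccc(O)c(O)c1 | target

**Step count and risks**

Total: 14 steps. Longest linear sequence: 11 steps (steps 1–5, 7, 10–14) from methyl (S)-3-hydroxybutanoate.

In order of risk:

Step 7. The enol may add to the wrong face of the β-carbon if the catalyst has to work against the intrinsic bias of the γ-branched enal. The C3 centre may also erode through γ-deprotonation of the acyl azolium, and the formyl ester may self-condense before it is captured. The fallback sets out from 7 and 9 and returns at 10, joining the two partners under iminium instead of acyl azolium activation. (R)-α,α-Diphenylprolinol trimethylsilyl ether (20 mol%) with benzoic acid in toluene at 0 °C should promote Michael addition of the enol of 9 to the Re face of the iminium ion of 7, the diphenyl(silyloxy)methyl group covering the Si face. The adduct should close to the cyclic hemiacetal methyl (4R)-2-hydroxy-4-[(2S,3S)-1-(PMB-oxy)-3-(TES-oxy)butan-2-yl]-3,4-dihydro-2H-pyran-5-carboxylate F1. Oxidation of this lactol with Dess–Martin periodinane (pyridine, CH2Cl2) then gives 10. Amine-catalysed Michael addition/hemiacetalisation of 1,3-dicarbonyl compounds with enals and lactol-to-lactone oxidation are both established, and the sequence needs neither quinone nor acyl azolium.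

Step 11. The freed C2 hydroxyl may lactonise onto the side-chain ester with expulsion of the hydroxytyrosol unit. The sequence may also stall at the lactol, or the aryl silyl and PMB ethers may be lost during the prolonged acid treatment that dehydration needs. The fallback sets out from 14 and returns at 17, separating desilylation from ring closure and replacing acid-catalysed dehydration by activation and base-induced elimination. AcOH–THF–H2O (3:1:1) at rt should cleave the TES ether and stop at lactol 16, which is then isolated. Mesylation of the anomeric hydroxyl (MsCl, Et3N, CH2Cl2, −20 → 0 °C) should give methyl (2S,3S,4R)-4-(2-{2-[3,4-bis(TBS-oxy)phenyl]ethoxy}-2-oxoethyl)-6-(methanesulfonyloxy)-2-methyl-3-[(PMB-oxy)methyl]tetrahydro-2H-pyran-5-carboxylate F2. F2 loses methanesulfonic acid in the same flask by elimination across C5–C6, since the C5 hydrogen is α to the ester, and so reaches 17.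

Step 5. Olefination of the α-branched aldehyde with the weakly nucleophilic formyl ylide may be sluggish, the product enal may be homologated a second time to the dienal, and the α-centre of the aldehyde may epimerise on prolonged heating. The fallback sets out from 6 and returns at 7, building the enal through the ester oxidation level. Horner–Wadsworth–Emmons olefination with triethyl phosphonoacetate (LiCl, i-Pr2NEt, MeCN, rt) should give ethyl (2E,4S,5S)-4-[(PMB-oxy)methyl]-5-(TES-oxy)hex-2-enoate F3. Reduction with (i-Bu)2AlH (CH2Cl2, −78 °C) should give (2E,4S,5S)-4-[(PMB-oxy)methyl]-5-(TES-oxy)hex-2-en-1-ol F4, and allylic oxidation with MnO2 (CH2Cl2, rt) gives 7.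

**Further compounds**

F1 | step 7 | methyl (4R)-2-hydroxy-4-[(2S,3S)-1-(PMB-oxy)-3-(TES-oxy)butan-2-yl]-3,4-dihydro-2H-pyran-5-carboxylate (anomer mixture) | OC1C[C@H]([C@@H](COCc2ccc(OC)cc2)[C@H](C)O[Si](CC)(CC)CC)C(C(=O)OC)=CO1
F2 | step 11 | methyl (2S,3S,4R)-4-(2-{2-[3,4-bis(TBS-oxy)phenyl]ethoxy}-2-oxoethyl)-6-(methanesulfonyloxy)-2-methyl-3-[(PMB-oxy)methyl]tetrahydro-2H-pyran-5-carboxylate | COC(=O)C1C(OS(C)(=O)=O)O[C@@H](C)[C@H](COCc2ccc(OC)cc2)[C@H]1CC(=O)OCCc1ccc(O[Si](C)(C)C(C)(C)C)c(O[Si](C)(C)C(C)(C)C)c1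
F3 | step 5 | ethyl (2E,4S,5S)-4-[(PMB-oxy)methyl]-5-(TES-oxy)hex-2-enoate | CCOC(=O)/C=C/[C@@H](COCc1ccc(OC)cc1)[C@H](C)O[Si](CC)(CC)CC
F4 | step 5 | (2E,4S,5S)-4-[(PMB-oxy)methyl]-5-(TES-oxy)hex-2-en-1-ol | OC/C=C/[C@@H](COCc1ccc(OC)cc1)[C@H](C)O[Si](CC)(CC)CC
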